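(The readings were computed from invented constants.)

The green flask stood closed and stirred with L at 0.800 of the X charge, and I had to say what it held at 2.0 d and whether any option was worth taking.

| setting | green | blue | flask |
|---|---|---|---|
| X | 2 M | 2 M | 2.0 M |
| L | 1.6 M | 2.4 M | 1.60 M |
| remark | the very flask that is asked about, followed so far | run made earlier |  |
| time |  |  | 2.0 d |

green run (percent of the X charged)

| time / h | G / % | X / % |
|---|---|---|
| 12.0 | 75.8 | 0 |
| 25.0 | 75.8 | 0.4 |
| 40.0 | 76.4 | 0.4 |
| 50.0 | 77.1 | 0.4 |

blue run (percent of the X charged)

| time / min | G / % | X / % |
|---|---|---|
| 5.00 | 20.3 | 67.7 |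
| 12.0 | 39.5 | 40.9 |
| 25.0 | 56.6 | 16.1 |
| 60.0 | 66.8 | 1.2 |

(standard deviation of a reading: 0.5 percentage points)

- north: at 2.0 d add L, 50.0% of the amount charged, then wait 4.0 d
- south-west: at 2.0 d take out 90% of the G then present, then wait 4.0 d
- north-east: change nothing and wait 4.0 d more

- removed G is counted in
- the earlier runs were read with a standard deviation of 0.5 percentage points
- additions bring no volume worth counting

1. G, in percent of the X first charged, at 2.0 d
2. the option that brings most further G ("none" if no option brings more than 2 percentage points) (north / south-west / north-east / none)
3. G present, with what was taken out counted in, in percent of the X first charged, after south-west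
4. G present, with what was taken out counted in, in percent of the X first charged, after north-east

I kept a ledger of X, which I took as the limiting reagent here though L was charged short of it, because green X read 0.4% at 50.0 h. The first entry was G. The second was a lost share, which I took as X that had met one L: blue, richer in L (1.20 against 0.800), read at its last point G at 67.6% of the X used, less than green's reading of 75.8% at 12.0 h.

So I carried a split number (a selectivity factor): G made per X lost, times the mean free L over the run, with L as a fraction of the X charge. The blue readings gave 2.17, and the green reading at 12.0 h gave 2.13, from a different L.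

For green, a first pass from the charge put the lost share at 0.270, so I took mean free L as 0.665 and reckoned G to close at 76.5%. The green reading of free X, 0.4%, was less than the 2 percentage points margin, and the green rise of 1.3 points stood against a scatter of 0.5 points per reading, so I said none and held G at my reckoned figure after south-west and after north-east.

The forecast gave 76.9% (76.2% to 77.5%), with 78.5% after south-west and 78.5% after north-east, and it chose north, reading “L nearly exhausted”, about 3% left. There I differed.

The flask gave 76.5%, with 76.5% after south-west, 76.5% after north-east and 0 points gained by north, so the answer was none. At 48.0 h it held X 0%, L 51.7% of its own charge, E 14.9% and Z 8.59%.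

    L + E ⇌ Z (K = 0.690 M⁻¹, k = 0.00249 M⁻¹ min⁻¹)
    X → G (k = 0.0500 min⁻¹)
    L → D (k = 5.05 × 10⁻⁵ min⁻¹)
    X + L → E (k = 0.0115 M⁻¹ min⁻¹)

The neighbouring flask, the same but with L at 0.64 M, went through the same ledger. L stood at 0.320 of the X charge, a first pass put the lost share at 0.129 and mean free L at 0.256, and the split number put G at 89.4%. That flask gave 89.3%, with E 8.70%, Z 2.02% and X 0%.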